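I decide to reckon this flask by one ratio, the L made per Z made.

| setting | oak | larch | cedar | flask |
|---|---|---|---|---|
| Q | 0.42 M | 0.66 M | 0.30 M | 0.30 M |
| G | 110 mM (held) | 110 mM (held) | 110 mM (held) | 110 mM (held) |
| J | 3 mM | 3 mM | 1.5 mM | 3.0 mM |
| remark | run made earlier | run made earlier | run made earlier |  |
| time |  |  |  | 8.0 h |

| run | time / h | L / % | Q / % |
|---|---|---|---|
| oak | 1.33 | 24.2 | 21.3 |
| oak | 2.50 | 27.1 | 0 |
| oak | 4.00 | 25.9 | 0 |
| oak | 5.00 | 27.5 | 0 |
| larch | 0.667 | 9.5 | 71.1 |
| larch | 1.50 | 19.5 | 33.1 |
| larch | 3.00 | 27.7 | 0 |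
| larch | 5.00 | 25.5 | 0.8 |
| cedar | 0.667 | 11.0 | 47.7 |
| cedar | 1.50 | 19.5 | 6.7 |
| cedar | 3.00 | 19.9 | 0 |
| cedar | 5.00 | 22.8 | 0 |

(each reading ± 1 percentage point)

- at the start none of E is dissolved
- candidate steps: G <-> E; Q + E + J -> J + L; Q + E -> Z; 2 J <-> X

- the L standing at 8.0 h, as a percentage of the Q charged
- concentration of E in solution at 8.0 h, in percent of saturation

Why that ratio? Q + E + J -> J + L and Q + E -> Z each take one Q and one E, so in the ratio of their rates at any moment [Q] and [E] cancel, and what stays is proportional to [J].

Does the comparison drift? J comes back at each turn, but 2 J <-> X can take it out of the working form. Counting the rest of the Q used as Z, larch reads L over Z at 0.490 at 0.667 h, more than the 0.346 at 5.00 h. So I expect the ratio to fall during a run, and I reckon with end-of-run values, which hold the early part.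

What is it worth at this J? Oak and larch share the J charge of the flask, and their late readings average 26.7 % L. That gives the selectivity factor, L over Z at the end of a run, of 0.365. My reckoning for the flask is therefore 26.7 %.

But cedar has half the J, so why doesn't the ratio halve? Cedar's last readings average 21.3 %, a ratio of 0.271. Oak and larch stand 1.34 times above that, less than the factor of 2.00 in J and close to its square root, 1.41. So I read most J as paired into X, with the ratio growing as the square root of the J charged.

And E? Larch used Q at 0.294 M/h on average, one E per Q, so the transfer constant is at least 2.68 /h. Its time, 0.373 h, is shorter than the 5.00 h left after cedar's reading of 0 % Q, so I put [E] in the flask at saturation.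

The forecast says 26.8 % and 100 %, “with no sign of L decaying”. The flask gives 28.6 % and 100 %.

    G ⇌ E, rate k1*(csat - [E]) (kL = 8.70 × 10⁻⁴ /s)
    Q + E + J → J + L (k = 3.60 /M²/s)
    Q + E → Z (k = 0.0110 /M/s)
    2 J ⇌ X (K = 920 /M, k = 0.260 /M/s)

In the flask, L over Z is 0.400 at 8.00 h, against 0.365 from the earlier runs. The neighbouring flask is this flask with 0.012 M of J, 4.00 times the charge. The square-root rule takes 0.365 to 0.730, which means 42.2 % L. The neighbouring flask gives 45.8 % L and 54.2 % Z, a ratio of 0.845. Free J in the neighbouring flask stands at 2.30 mM against 1.03 mM in the flask, with 80.9 % of the catalyst charged held as X.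

(Readings and results are simulated on assumed constants.)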